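**The trap.** Do not assume that a larger reagent charge gives a larger [target] at the end: target decays as well as forms, so the figure asked, the free form in the first phase, is a balance at one moment.

    reagent in the reaction phase ⇌ reagent in the second phase, rate k1*([reagent in the reaction phase] - [reagent in the second phase]/K1) per volume of the first phase (K1 = 6.08, k1 = 0.333 s⁻¹)
    starting material + reagent in the reaction phase → target (k2 = 57000 L mol⁻¹ s⁻¹)
    target ⇌ product in the second phase, rate k3*([target] - [product in the second phase]/K3) per volume of the first phase (K3 = 11.7, k3 = 17.8 s⁻¹)
    target → decomposed product (k4 = 1.57 s⁻¹)
    2 starting material → self-condensation product (k5 = 118 L mol⁻¹ s⁻¹)

all flasks: starting material 0.20 mM; time 6.0 s; volume of the second phase over the first 1.0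
- north: reagent in the second phase 0.400 mM
- south-east: reagent in the second phase 0.500 mM
- east: reagent in the second phase 0.800 mM
- west: reagent in the second phase 1.20 mM
- north-west: reagent in the second phase 2.00 mM

- percentages count the starting material that a species holds: one self-condensation product counts as two
- target is meant together with its product in the second phase
- where a step has two of a species, its rate is k times that concentration squared, and two are used at each turn
- in the second phase: reagent in the second phase, product in the second phase; everything else is in the first
- charges count per volume of the first phase; a concentration in a rate is the amount of a species over the volume of its own phase; every rate counts per litre of the first phase
- the concentration of target that is asked is that of its free form alone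
- "hardly changes" means that all values lie within two and a half points (for a concentration: within two and a half percent of the largest)
- run time (north): 6.0 s

* [target] (only what is free in solution, in the first phase) at the end for north, south-east, east, west, north-west, in this order
* how that number moves from the first to the last of them (falls all the way / rises all the way / hardly changes / rises, then falls / falls, then rises)

**Fast steps.** Treat target and product in the second phase as one pool at partition equilibrium, because transfer at 17.8 s⁻¹ outruns decomposition at 1.57 s⁻¹. The free share of that pool is then 0.0787. Treat reagent in the reaction phase as a short-lived quasi-steady-state intermediate while starting material lasts, because in north its half-life by reaction with starting material as charged, 0.061 s, is shorter than the 2.08 s of the transfer. The transfer is then the rate-limiting step, and it supplies reagent at its coefficient times [reagent in the second phase] over the partition ratio, 0.0219 mM s⁻¹ in north.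

**Delivery number.** Define the delivery number, the reagent the transfer brings across in the run time per starting material charged 0.657; north has this value. South-east has 0.822, east 1.31, west 1.97 and north-west 3.29. Below 1, expect starting material to outlast the run and free target to climb with the charge. Above it, expect starting material to end early and the pool to decay afterwards. Score each shape by how well the delivery numbers at the two ends of the row fit it: north stands below 1 and north-west above it, so commit to rises, then falls, with a top near east.

**One number?** It gives direction, not height. The pool decays at 0.124 s⁻¹, which over the run makes 0.742 decay times. A steady feed into that pool gives 0.00731 mM free target in north. A feed stopping at run time over delivery number gives 0.00841 mM in north-west. Both ignore self-condensation.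

**The forecast.** It reads 0.0061 mM, 0.0075 mM, 0.0087 mM, 0.0082 mM, 0.0077 mM, shape rises, then falls, on these grounds: “at higher charges the pool forms earlier and has longer to decay, so the value peaks and then falls”. Its north and north-west values stand lower than mine.

**The flask.** The row gives 0.00568 mM, 0.00692 mM, 0.00879 mM, 0.00807 mM, 0.00757 mM, shape rises, then falls. East, the highest point, ends with starting material at 3.06 %. The row's turn reads 0.79 mM of reagent in the second phase, a delivery number of 1.29. In north-west the delivery number puts the consumption of starting material at 1.83 s, and at 3.00 s starting material stands at 0.613 %.

The numbers of this flask were set for the occasion; no experiment stands behind them.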